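**Retrosynthetic overview**
- The target is unmasked from its C2 silyl ether; the side-chain oxirane (C10–C11) comes from a Shi epoxidation of a prenyl alkene, itself made by cross-metathesis of a terminal vinyl group with 2-methyl-2-butene.
- The ring oxirane (C4–C5) comes from peracid epoxidation anti to the pseudo-axial C3 angelate; both angelates are installed together on a C3,C8-diol.
- Key C8–C9 bond: asymmetric allylboration of a 2-(cyclohexenyl)acrolein with B-allyldiisopinocampheylborane, which sets C8.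
- The enal comes from (S)-carvone: Rubottom α'-hydroxylation (C2), ene-type allylic chlorination then acetate (C8 oxygen), Luche reduction then Mitsunobu inversion (C3).
- Ring order: the carbocycle is carvone's own ring and is never built; the C4–C5 oxirane is closed first (step 12), the C10–C11 oxirane last (step 14).

Assumption (locants used below): ring C1 (bears the side chain), C2 (free OH in the target), C3 (angelate), C4 (methyl), C5, C6; side chain C7(=CH2), C8 (angelate), C9, C10, C11; angelate = (2Z)-2-methylbut-2-enoate, TBS = tert-butyldimethylsilyl.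

**Step 1**
Reactants: 1 (S)-(+)-carvone, (5S)-2-methyl-5-(prop-1-en-2-yl)cyclohex-2-en-1-one
Product: 3 trimethyl{[(3S)-6-methyl-3-(prop-1-en-2-yl)cyclohexa-1,5-dien-1-yl]oxy}silane, via lithium dienolate 2 (not isolated)
Conditions: LiN(i-Pr)2, THF, −78 °C; TMSCl, −78 → 0 °C
Reagents that add atoms: TMSCl, C[Si](C)(C)Cl; LiN(i-Pr)2, CC(C)N([Li])C(C)C (its lithium stays only in intermediate 2)
Why: Kinetic α'-deprotonation of the enone at its only CH2 next to the carbonyl gives the cross-conjugated dienolate, which is O-silylated (silyl enol ether formation) without touching the existing stereocentre.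

**Step 2**
Reactants: 3 the TMS dienol ether
Product: 5 (5R,6R)-6-hydroxy-2-methyl-5-(prop-1-en-2-yl)cyclohex-2-en-1-one (trans), via alpha-trimethylsilyloxy ketone 4 (not isolated)
Conditions: mCPBA (1.05 equiv), NaHCO3, CH2Cl2, −20 → 0 °C; then 1 M HCl, THF, 0 °C
Reagents that add atoms: mCPBA, OOC(=O)c1cccc(Cl)c1
Why: Rubottom oxidation, in which the peracid attacks the electron-rich enol ether on the face anti to the adjacent isopropenyl group, so after silyl shift and hydrolysis the new hydroxyl (C2 of the target) is trans to the side chain.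

**Step 3**
Reactants: 5 the trans α'-hydroxy enone
Product: 6 (5R,6R)-6-{[tert-butyl(dimethyl)silyl]oxy}-2-methyl-5-(prop-1-en-2-yl)cyclohex-2-en-1-one
Conditions: TBSCl, imidazole, DMF, rt
Reagents that add atoms: TBSCl, CC(C)(C)[Si](C)(C)Cl
Why: Imidazole-promoted silylation protects the hydroxyl that must stay free of acyl groups until the end, and the trans arrangement is also the thermodynamic one so no epimerisation is expected.

**Step 4**
Reactants: 6 the TBS-protected enone
Product: 7 (5R,6R)-6-{[tert-butyl(dimethyl)silyl]oxy}-5-(3-chloroprop-1-en-2-yl)-2-methylcyclohex-2-en-1-one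
Conditions: Ca(OCl)2, CO2 (dry ice), CH2Cl2/H2O, 0 °C
Reagents that add atoms: Ca(OCl)2, [Ca+2].[O-]Cl.[O-]Cl
Why: Ene-type allylic chlorination by HOCl generated in the flask attacks only the electron-rich isopropenyl group (the ring alkene is deactivated by conjugation) and shifts the double bond to give the 2-(chloromethyl)vinyl unit, as in the known carvone to 10-chlorocarvone conversion.

**Step 5**
Reactants: 7 the allylic chloride
Product: 8 2-[(1R,6R)-6-{[tert-butyl(dimethyl)silyl]oxy}-4-methyl-5-oxocyclohex-3-en-1-yl]prop-2-en-1-yl acetate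
Conditions: KOAc, Bu4NI (cat.), DMF, 40 °C
Reagents that add atoms: KOAc, CC(=O)[O-].[K+]
Why: Iodide-assisted SN2 displacement of the primary allylic chloride by acetate (the SN2' path gives the same product) installs the future C8 oxygen in masked form.

**Step 6**
Reactants: 8 the keto acetate
Product: 9 2-[(1R,5R,6R)-6-{[tert-butyl(dimethyl)silyl]oxy}-5-hydroxy-4-methylcyclohex-3-en-1-yl]prop-2-en-1-yl acetate
Conditions: NaBH4, CeCl3·7H2O, MeOH, −20 °C
Reagents that add atoms: none
Why: Luche reduction is strictly 1,2 and is expected to deliver hydride axially to the half-chair with both substituents equatorial, giving the pseudo-equatorial C3 alcohol (trans to the silyloxy group, cis to the side chain, to be confirmed by a large H2–H3 coupling), which is the epimer that the next step inverts.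

**Step 7**
Reactants: 9 the pseudo-equatorial allylic alcohol
Product: 10 (1S,5R,6R)-5-[3-(acetyloxy)prop-1-en-2-yl]-6-{[tert-butyl(dimethyl)silyl]oxy}-2-methylcyclohex-2-en-1-yl 4-nitrobenzoate
Conditions: 4-O2NC6H4CO2H, PPh3, DIAD, THF, 0 °C → rt
Reagents that add atoms: 4-nitrobenzoic acid, OC(=O)c1ccc(cc1)[N+](=O)[O-]
Why: Mitsunobu reaction, in which the carboxylate displaces the alkoxyphosphonium by SN2 and so inverts C3 to the pseudo-axial ester, establishing the C2/C3 cis relationship of the target.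

**Step 8**
Reactants: 10 the acetate 4-nitrobenzoate
Product: 11 (1S,5R,6R)-6-{[tert-butyl(dimethyl)silyl]oxy}-5-(3-hydroxyprop-1-en-2-yl)-2-methylcyclohex-2-en-1-ol
Conditions: i-Bu2AlH (5 equiv), CH2Cl2, −78 °C; aq. KNaC4H4O6
Reagents that add atoms: none
Why: Reductive ester cleavage of both esters at low temperature breaks only acyl C–O bonds (configuration retained) and avoids the basic alkoxide conditions that could move the silyl group to the cis C3 oxygen.

**Step 9**
Reactants: 11 the diol
Product: 12 2-[(1R,5S,6R)-6-{[tert-butyl(dimethyl)silyl]oxy}-5-hydroxy-4-methylcyclohex-3-en-1-yl]prop-2-enal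
Conditions: TEMPO (10 mol %), PhI(OAc)2, CH2Cl2, rt
Reagents that add atoms: none
Why: Oxoammonium (TEMPO) oxidation is selective for the primary allylic alcohol over the hindered secondary one, and the trans-1,3 relationship of C3–OH and the acrolein unit prevents lactol or oxa-Michael ring closure.

**Step 10**
Reactants: 12 the hydroxy enal; 13 B-allyldiisopinocampheylborane with both isopinocampheyl groups from (+)-α-pinene (the reagent obtained from (−)-Ipc2BOMe and allylmagnesium bromide, used as a commercial pentane solution, 2.2 equiv)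
Product: 15 (1S,5R,6R)-6-{[tert-butyl(dimethyl)silyl]oxy}-5-[(3S)-3-hydroxyhexa-1,5-dien-2-yl]-2-methylcyclohex-2-en-1-ol, via C8 O-borinate 14 (not isolated)
Conditions: Et2O/pentane, −78 °C; then pH 7 buffer, MeOH, 30 % H2O2, 0 °C → rt
Reagents that add atoms: none
Why: Brown asymmetric allylboration, a carbonyl allylation through a closed chair transition state in which this reagent adds allyl to the Si face of the aldehyde, forms the C8–C9 bond and sets C8 as S under reagent control; it is fast enough at −78 °C that the free C3 hydroxyl does not interfere.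

**Step 11**
Reactants: 15 the C3,C8-diol; 16 angelic acid, (2Z)-2-methylbut-2-enoic acid
Product: 18 (3S)-2-[(1R,5S,6R)-6-{[tert-butyl(dimethyl)silyl]oxy}-4-methyl-5-{[(2Z)-2-methylbut-2-enoyl]oxy}cyclohex-3-en-1-yl]hexa-1,5-dien-3-yl (2Z)-2-methylbut-2-enoate, via mixed angelic 2,4,6-trichlorobenzoic anhydride 17 (not isolated)
Conditions: 16 (6 equiv), 2,4,6-Cl3C6H2COCl, Et3N, PhMe, rt; then 15, 75 °C
Reagents that add atoms: 2,4,6-trichlorobenzoyl chloride, O=C(Cl)c1c(Cl)cc(Cl)cc1Cl (its atoms stay only in intermediate 17)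
Why: Yamaguchi-type esterification through the mixed anhydride without DMAP acylates both secondary alcohols with retention at carbon and keeps the Z geometry, avoiding isomerisation to tiglate.

**Step 12**
Reactants: 18 the bis-angelate
Product: 19 (3S)-2-[(1R,2R,3R,4R,5R)-2-{[tert-butyl(dimethyl)silyl]oxy}-4,5-epoxy-4-methyl-3-{[(2Z)-2-methylbut-2-enoyl]oxy}cyclohexyl]hexa-1,5-dien-3-yl (2Z)-2-methylbut-2-enoate (oxirane cis to the side chain, trans to the C3 ester)
Conditions: mCPBA (1.1 equiv), NaHCO3, CH2Cl2, 0 °C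
Reagents that add atoms: mCPBA, OOC(=O)c1cccc(Cl)c1
Why: Prilezhaev epoxidation picks the trisubstituted ring alkene (the others are a hindered 1,1-disubstituted allylic ester, a monosubstituted vinyl and two electron-poor enoates), and the peracid approaches anti to the C3 angelate, which A1,2 strain with the C4 methyl holds pseudo-axial, so the oxirane forms cis to the side chain.

**Step 13**
Reactants: 19 the ring epoxide with terminal vinyl group; 20 2-methyl-2-butene (large excess)
Product: 21 (3S)-2-[(1R,2R,3R,4R,5R)-2-{[tert-butyl(dimethyl)silyl]oxy}-4,5-epoxy-4-methyl-3-{[(2Z)-2-methylbut-2-enoyl]oxy}cyclohexyl]-6-methylhepta-1,5-dien-3-yl (2Z)-2-methylbut-2-enoate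
Conditions: RuCl2(=CHPh)(PCy3)(H2IMes) (second-generation Grubbs catalyst, 5 mol %), CH2Cl2, 40 °C
Reagents that add atoms: none
Why: Olefin cross-metathesis converts the terminal vinyl group into the prenyl-type trisubstituted alkene with loss of propene, while the hindered 1,1-disubstituted alkene and the angelate alkenes do not react.

**Step 14**
Reactants: 21 the prenyl compound
Product: 22 the 2-O-TBS ether of the target, (1R,2R,3R,4R,5R,8S,10R)
Conditions: D-fructose-derived Shi ketone (30 mol %), 2KHSO5·KHSO4·K2SO4 (Oxone), K2CO3, Bu4NHSO4, MeCN/CH2(OMe)2/aq. Na2B4O7 buffer, 0 °C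
Reagents that add atoms: Oxone (active component KHSO5), [K+].[O-]S(=O)(=O)OO
Why: Shi asymmetric epoxidation with the chiral dioxirane from the D-fructose ketone reacts only at the electron-rich trisubstituted alkene through the spiro transition state and gives the 10R oxirane under reagent control.

**Step 15**
Reactants: 22 the silyl ether of the target
Product: 23 CNP0296086.5, (1R,2R,3R,4R,5R,8S,10R)-3,8-bis(angeloyloxy)-4,5:10,11-diepoxybisabol-7(14)-en-2-ol
Conditions: HF·pyridine, pyridine, THF, 0 °C → rt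
Reagents that add atoms: none
Why: Fluoride-mediated desilylation under buffered, non-basic conditions frees the C2 hydroxyl without 3→2 acyl migration and is expected to leave both oxiranes intact.

**Compound list**
1 | (S)-(+)-carvone | C=C(C)[C@H]1CC=C(C)C(=O)C1 | starting material
2 | lithium (3S)-6-methyl-3-(prop-1-en-2-yl)cyclohexa-1,5-dien-1-olate | C=C(C)[C@H]1CC=C(C)C(O[Li])=C1 | intermediate
3 | trimethyl{[(3S)-6-methyl-3-(prop-1-en-2-yl)cyclohexa-1,5-dien-1-yl]oxy}silane | C=C(C)[C@H]1CC=C(C)C(O[Si](C)(C)C)=C1 | intermediate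
4 | (5R,6R)-2-methyl-5-(prop-1-en-2-yl)-6-[(trimethylsilyl)oxy]cyclohex-2-en-1-one | C=C(C)[C@H]1CC=C(C)C(=O)[C@@H]1O[Si](C)(C)C | intermediate
5 | (5R,6R)-6-hydroxy-2-methyl-5-(prop-1-en-2-yl)cyclohex-2-en-1-one | C=C(C)[C@H]1CC=C(C)C(=O)[C@@H]1O | intermediate
6 | (5R,6R)-6-(TBS-oxy)-2-methyl-5-(prop-1-en-2-yl)cyclohex-2-en-1-one | C=C(C)[C@H]1CC=C(C)C(=O)[C@@H]1O[Si](C)(C)C(C)(C)C | intermediate
7 | (5R,6R)-6-(TBS-oxy)-5-(3-chloroprop-1-en-2-yl)-2-methylcyclohex-2-en-1-one | C=C(CCl)[C@H]1CC=C(C)C(=O)[C@@H]1O[Si](C)(C)C(C)(C)C | intermediate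
8 | 2-[(1R,6R)-6-(TBS-oxy)-4-methyl-5-oxocyclohex-3-en-1-yl]prop-2-en-1-yl acetate | C=C(COC(C)=O)[C@H]1CC=C(C)C(=O)[C@@H]1O[Si](C)(C)C(C)(C)C | intermediate
9 | 2-[(1R,5R,6R)-6-(TBS-oxy)-5-hydroxy-4-methylcyclohex-3-en-1-yl]prop-2-en-1-yl acetate | C=C(COC(C)=O)[C@H]1CC=C(C)[C@@H](O)[C@@H]1O[Si](C)(C)C(C)(C)C | intermediate
10 | (1S,5R,6R)-5-[3-(acetyloxy)prop-1-en-2-yl]-6-(TBS-oxy)-2-methylcyclohex-2-en-1-yl 4-nitrobenzoate | C=C(COC(C)=O)[C@H]1CC=C(C)[C@H](OC(=O)c2ccc(cc2)[N+](=O)[O-])[C@@H]1O[Si](C)(C)C(C)(C)C | intermediate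
11 | (1S,5R,6R)-6-(TBS-oxy)-5-(3-hydroxyprop-1-en-2-yl)-2-methylcyclohex-2-en-1-ol | C=C(CO)[C@H]1CC=C(C)[C@H](O)[C@@H]1O[Si](C)(C)C(C)(C)C | intermediate
12 | 2-[(1R,5S,6R)-6-(TBS-oxy)-5-hydroxy-4-methylcyclohex-3-en-1-yl]prop-2-enal | C=C(C=O)[C@H]1CC=C(C)[C@H](O)[C@@H]1O[Si](C)(C)C(C)(C)C | intermediate
13 | B-allyldiisopinocampheylborane from (+)-α-pinene | C=CCB([C@@H]1C[C@@H]2C[C@H]([C@H]1C)C2(C)C)[C@@H]1C[C@@H]2C[C@H]([C@H]1C)C2(C)C | starting material
14 | C8 O-diisopinocampheylborinate of 15 | C=C([C@H](CC=C)OB([C@@H]1C[C@@H]2C[C@H]([C@H]1C)C2(C)C)[C@@H]3C[C@@H]4C[C@H]([C@H]3C)C4(C)C)[C@H]5CC=C(C)[C@H](O)[C@@H]5O[Si](C)(C)C(C)(C)C | intermediate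
15 | (1S,5R,6R)-6-(TBS-oxy)-5-[(3S)-3-hydroxyhexa-1,5-dien-2-yl]-2-methylcyclohex-2-en-1-ol | C=C([C@H](CC=C)O)[C@H]1CC=C(C)[C@H](O)[C@@H]1O[Si](C)(C)C(C)(C)C | intermediate
16 | angelic acid, (2Z)-2-methylbut-2-enoic acid | C/C=C(/C)C(=O)O | starting material
17 | (2Z)-2-methylbut-2-enoic 2,4,6-trichlorobenzoic anhydride | C/C=C(/C)C(=O)OC(=O)c1c(Cl)cc(Cl)cc1Cl | intermediate
18 | (3S)-2-[(1R,5S,6R)-6-(TBS-oxy)-4-methyl-5-(angeloyloxy)cyclohex-3-en-1-yl]hexa-1,5-dien-3-yl angelate | C=C([C@H](CC=C)OC(=O)/C(C)=C\C)[C@H]1CC=C(C)[C@H](OC(=O)/C(C)=C\C)[C@@H]1O[Si](C)(C)C(C)(C)C | intermediate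
19 | 4,5-epoxide of 18, (1R,2R,3R,4R,5R,8S) | C=C([C@H](CC=C)OC(=O)/C(C)=C\C)[C@H]1C[C@H]2O[C@@]2(C)[C@H](OC(=O)/C(C)=C\C)[C@@H]1O[Si](C)(C)C(C)(C)C | intermediate
20 | 2-methyl-2-butene | CC=C(C)C | starting material
21 | 10,11-alkene precursor (prenyl compound), (1R,2R,3R,4R,5R,8S) | C=C([C@H](CC=C(C)C)OC(=O)/C(C)=C\C)[C@H]1C[C@H]2O[C@@]2(C)[C@H](OC(=O)/C(C)=C\C)[C@@H]1O[Si](C)(C)C(C)(C)C | intermediate
22 | 2-O-TBS ether of the target, (1R,2R,3R,4R,5R,8S,10R) | C=C([C@H](C[C@H]1OC1(C)C)OC(=O)/C(C)=C\C)[C@H]1C[C@H]2O[C@@]2(C)[C@H](OC(=O)/C(C)=C\C)[C@@H]1O[Si](C)(C)C(C)(C)C | intermediate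
23 | CNP0296086.5 | C=C([C@H](C[C@H]1OC1(C)C)OC(=O)/C(C)=C\C)[C@H]1C[C@H]2O[C@@]2(C)[C@H](OC(=O)/C(C)=C\C)[C@@H]1O | target

**Totals**
Total step count: 15. Longest linear sequence: 15 steps (1 → 23); the route is linear, with 13, 16 and 20 bought.

**Steps most likely to fail, with fallbacks**

Step 7 (Mitsunobu inversion at the hindered allylic C3; risks are elimination to the diene and SN2' ester). The fallback sets out from compound 9. DCC with CuCl (cat.) in THF converts the C3 hydroxyl under neutral conditions into the O-alkyl-N,N'-dicyclohexylisourea F1, with C3 unchanged. Heating F1 with 4-nitrobenzoic acid in toluene at 80 °C protonates the isourea, and the carboxylate displaces dicyclohexylurea with inversion. This comes back to the route at compound 10.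

Step 11 (double angeloylation; risks are an unreacted pseudo-axial C3 hydroxyl and Z→E isomerisation to tiglate). The fallback sets out from compound 15. Both hydroxyls are esterified with 2-[bis(2,2,2-trifluoroethoxy)phosphoryl]propanoic acid (DCC, DMAP, CH2Cl2), a small saturated acid that cannot isomerise, to give the bis(phosphonopropanoate) F2. A double Still–Gennari olefination (KN(SiMe3)2, 18-crown-6, THF, −78 °C, then acetaldehyde) then builds both Z-configured 2-methylbut-2-enoates on the substrate. This comes back to the route at compound 18.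

Step 15 (final desilylation; risks are acid opening of the 2,2-dimethyloxirane and slow cleavage of the hindered silyl ether). The fallback sets out from compound 19, before the side-chain oxirane exists. HF·pyridine in THF/pyridine removes the silyl group to give the desilylated vinyl epoxide F3. Cross-metathesis of F3 with 20 under the step 13 conditions gives the desilylated prenyl epoxide F4. Shi epoxidation of F4 (free hydroxyl tolerated, short reaction at 0 °C) then gives the product directly, coming back to the route at compound 23.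

**Further compounds**
F1 | step 7 | O-alkyl-N,N'-dicyclohexylisourea of 9 (C3 configuration as in 9) | C=C(COC(C)=O)[C@H]1CC=C(C)[C@@H](OC(=NC2CCCCC2)NC2CCCCC2)[C@@H]1O[Si](C)(C)C(C)(C)C
F2 | step 11 | C3,C8-bis{2-[bis(2,2,2-trifluoroethoxy)phosphoryl]propanoate} of 15 (phosphonate α-carbons as epimer mixture) | C=C([C@H](CC=C)OC(=O)C(C)P(=O)(OCC(F)(F)F)OCC(F)(F)F)[C@H]1CC=C(C)[C@H](OC(=O)C(C)P(=O)(OCC(F)(F)F)OCC(F)(F)F)[C@@H]1O[Si](C)(C)C(C)(C)C
F3 | step 15 | desilylated vinyl epoxide (19 with free C2 hydroxyl) | C=C([C@H](CC=C)OC(=O)/C(C)=C\C)[C@H]1C[C@H]2O[C@@]2(C)[C@H](OC(=O)/C(C)=C\C)[C@@H]1O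
F4 | step 15 | desilylated prenyl epoxide (21 with free C2 hydroxyl) | C=C([C@H](CC=C(C)C)OC(=O)/C(C)=C\C)[C@H]1C[C@H]2O[C@@]2(C)[C@H](OC(=O)/C(C)=C\C)[C@@H]1O
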